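# Synthesis proposal: (3S,4S,3'R)-4-hydroxyalloxanthin by end-selective enzymatic C4 hydroxylation of alloxanthin

## The problem

The target is a C40 carotenoid: two 2,6,6-trimethylcyclohexene rings are joined through C7≡C8 and C7'≡C8' to an all-E chain of seven double bonds. The chain has to be assembled without losing the E geometry at C9=C10 and C9'=C10', which isomerises unusually easily next to a triple bond. Ring A (C1–C6) carries a trans 3,4-diol (3S,4S) and ring B (C1'–C6') a single 3'R carbinol. C3 is adjacent to C4 and can steer it, but C3' lies more than twenty bonds away, so it must be introduced enantiopure on its own. The polyene does not tolerate light, oxygen, acid or iodine. The C4 carbinol is allylic to C5=C6 and conjugated onward to the alkyne, so it ionises and oxidises readily and should appear as late as possible. The decisive feature is that removal of the C4 oxygen leaves (3R,3'R)-alloxanthin, whose two rings are exchanged by a C2 axis through C15=C15'. Each ring has one allylic ring methylene, C4, between carbinol C3 and alkene C5=C6, and hydroxylation at either end gives the same triol. The change of the C3 descriptor from R to S is only a change of CIP priority. The task therefore divides into a two-directional synthesis of a symmetric diol from one chiral ring block, and one selective C–H oxidation.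

## Retrosynthesis

**15 ⇒ 14 (C4–O).** The only bond cut is C4–O of ring A, which leads back to alloxanthin 14. Any cut inside the chain (C11=C12 on one side, or C15=C15') would need a separately built dioxygenated ring and an unsymmetrical assembly. This cut removes one stereocentre and all end differentiation. The forward reaction must hydroxylate C4 on the face anti to C3–OH, stop at the alcohol and touch only one end. No small reagent does this, so it is assigned to an engineered cytochrome P450 of the carotenoid C4-oxygenase class.

**14 ⇒ 13 ⇒ 10 + 11 (C11=C12 and C11'=C12').** After formal silylation to 13, both disubstituted double bonds flanking the central C10 unit are cut. This gives two equivalents of C15 phosphonium salt 10 and the commercial C10 dialdehyde 11; the mono-condensation product 12 is passed through in the flask. Against a C15=C15' cut (two C20 halves) or a C7≡C8 cut (sulfone chemistry), this uses one chiral building block twice and a purchased centre piece. The forward Wittig reaction must give E olefins and must not disturb C9=C10; this is why a tributylphosphonium salt is chosen and the hydroxyls are kept silylated.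

**10 ⇒ 9 ⇒ 8 (C11–P, C11–Br).** The salt is traced through allylic bromide 9 to dienynol 8. Direct salt formation from the alcohol with a phosphine hydrobromide would pass through an allyl cation delocalised onto C9 and risk the 9Z isomer. Two SN2 displacements at the primary carbon avoid this.

**8 ⇒ 6 + 7 (C6–C7).** The sp2–sp bond between ring and alkyne is cut to enol triflate 6 and the commercial (E)-enynol 7. The neighbouring option, acetylide addition to ketone 4 followed by dehydration, would need a protected enynol, a differentiated triol and a dehydration of a tertiary propargylic alcohol. The Sonogashira coupling delivers the C5=C6 double bond already in place and needs no protection of 7.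

**6 ⇒ 4 ⇒ 3 (C–OTf, O–Si).** Triflate 6 comes from silyl ether 4 through its only possible enolate 5. C6 of 4 carries the sole α-hydrogen, so regiochemistry is not an issue, and the methyl stereocentre is erased once it has done its work.

**3 ⇒ 2 ⇒ 1 (two C–H bonds).** Actinol 3 is reached from ketoisophorone 1 by two enzymatic reductions via levodione 2. The first sets the methyl centre, the second the carbinol that becomes C3 and C3'. Both are established biocatalytic reductions starting from a bulk chemical.

## Roads not taken

**Alternative 1:** Both C–O bonds of ring A are traced to a C3=C4 alkene in a small ring dienyne, trimethylsilyl-capped A2. The forward key step is a Jacobsen–Katsuki epoxidation of this cis-disubstituted alkene with NaOCl and chiral N,N'-bis(3,5-di-tert-butylsalicylidene)-1,2-cyclohexanediaminomanganese chloride, giving vinyl epoxide A1. Opening at allylic C4 with inversion then fixes the trans-diol.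
- Merits: one catalytic step encodes both ring A centres, the trans relationship follows from SN2 inversion, and every reaction class is known.
- Weak points: A1 is an acid-labile vinyl epoxide that can also open in the SN2' sense at C6. The enantioselectivity on this particular conjugated diene is not assured. A1 supplies ring A only, so ring B still has to be made from 3 and the chain joined by two different olefinations.
- Comparison: in predictability at C4 this road is better than the enzymatic step. The chosen plan sets against it a single ring block used twice, a much shorter sequence, and a C4 hydroxyl that enters last and never meets a reagent.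

**Alternative 2:** The cut is at both triple bonds. The lithiated ring sulfones A5 (3R) and A6 (3S,4S, bis-silylated) are added in turn to crocetindial A4. The alkoxides are trapped with ClP(O)(OEt)2 and excess t-BuOK expels phosphate and then benzenesulfinate, giving tris-silyl ether A3.
- Merits: it is the most convergent design. A4 brings all seven chain double bonds with fixed E geometry, and A3 is one desilylation from the target.
- Weak points: two different nucleophiles must add to a symmetric dialdehyde, so the first addition is statistical. The anion of A6 shares its charge with C5, which is β to the C4 silyloxy group, so vinylogous loss of silanolate threatens. The dioxygenated ring still has to be built with two stereocentres.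
- Comparison: in certainty of where the oxygens sit it is superior. The chosen plan answers with one ring synthesis instead of two. It also has a statistical element, but there the unreacted partner (14) is simply recycled, whereas mis-coupling here consumes the costly ring A sulfone.

**Alternative 3:** The cut is at C15=C15'. The ylide from the 3'R C20 phosphonium salt A8 condenses with the 3,4-bis-silylated C20 aldehyde A9 to give bis-silyl ether A7.
- Merits: this is classical carotenoid practice. A central Z isomer is hindered and reverts thermally, each half carries its own stereochemistry, and nothing is statistical.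
- Weak points: two different C20 halves each need their own chain extension, so it is the longest road, and the dioxygenated ring of A9 must again be made de novo.
- Comparison: step for step this is the safest of the four plans and clearly safer than the chosen key step. The chosen plan sets against it roughly half the operations and one building block. Its intermediates 8 and 12 also feed a convergent fallback of this kind if the enzyme fails.

Key step: step 10

Assumption: all chain double bonds are E as drawn, the 3,4-diol is trans, and C3 of the target has the same spatial arrangement as C3 of (3R,3'R)-alloxanthin, the S descriptor arising only from the higher CIP rank of the oxygenated C4.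

## Route

Step 1
Reactants: 1 ketoisophorone (2,6,6-trimethylcyclohex-2-ene-1,4-dione)
Product: 2 (6R)-2,2,6-trimethylcyclohexane-1,4-dione ((6R)-levodione)
Conditions: ene-reductase OYE2 (old yellow enzyme of Saccharomyces cerevisiae), NADP+ (cat.), glucose dehydrogenase, D-glucose, phosphate buffer pH 7.0 (pH-stat), 30 °C
Reagents that add atoms: none
Why: Asymmetric ene-reduction: flavin hydride adds to the activated C=C and an active-site tyrosine protonates the neighbouring carbon from the opposite face, the binding mode of the dione fixing the methyl-bearing carbon as R; this is an established biocatalytic reduction of this substrate.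

Step 2
Reactants: 2 (6R)-levodione
Product: 3 (4R,6R)-4-hydroxy-2,2,6-trimethylcyclohexan-1-one ((4R,6R)-actinol)
Conditions: levodione reductase (Corynebacterium aquaticum), NAD+ (cat.), glucose dehydrogenase, D-glucose, phosphate buffer pH 7.0 (pH-stat), 30 °C
Reagents that add atoms: none
Why: Ketoreductase reduction: hydride is delivered only to the C4 carbonyl (C1 is shielded by three methyl groups) and from the face that gives the 4R alcohol trans to the C6 methyl; the enzyme sets this centre, which becomes C3 and C3' of the carotenoid.

Step 3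
Reactants: 3 (4R,6R)-actinol
Product: 4 (4R,6R)-4-[(tert-butyldimethylsilyl)oxy]-2,2,6-trimethylcyclohexan-1-one
Conditions: TBSCl, imidazole, DMF, rt
Reagents that add atoms: tert-butyldimethylsilyl chloride, CC(C)(C)[Si](C)(C)Cl
Why: Standard silylation of a secondary alcohol; the ether should withstand the amide base, the palladium coupling, the Appel reaction and the methoxide of the later steps.

Step 4
Reactants: 4 silyl ether of actinol
Product: 6 (4R)-4-[(tert-butyldimethylsilyl)oxy]-2,6,6-trimethylcyclohex-1-en-1-yl trifluoromethanesulfonate, via lithium enolate 5 (not isolated)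
Conditions: LiN(i-Pr)2, THF, −78 to 0 °C; PhNTf2, 0 °C to rt
Reagents that add atoms: N-phenylbis(trifluoromethanesulfonimide), O=S(=O)(N(c1ccccc1)S(=O)(=O)C(F)(F)F)C(F)(F)F
Why: Enolate O-triflation: C6 holds the only α-hydrogen (C2 is quaternary), so a single tetrasubstituted enol triflate can form; the C6 stereocentre is erased here, while the carbinol centre is untouched.

Step 5
Reactants: 6 enol triflate; 7 (E)-3-methylpent-2-en-4-yn-1-ol
Product: 8 (2E)-5-[(4R)-4-[(tert-butyldimethylsilyl)oxy]-2,6,6-trimethylcyclohex-1-en-1-yl]-3-methylpent-2-en-4-yn-1-ol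
Conditions: Pd(PPh3)4 (cat.), CuI (cat.), Et3N, DMF, rt
Reagents that add atoms: none
Why: Sonogashira coupling: oxidative addition of the C–OTf bond to zerovalent palladium, transmetalation from the copper acetylide and reductive elimination form the C6–C7 bond with the ring alkene already in place; the slim alkyne tolerates the flanked triflate, the free primary alcohol is compatible and the E alkene of 7 is not involved.

Step 6
Reactants: 8 silylated dienynol
Product: 9 tert-butyl{[(1R)-4-[(3E)-5-bromo-3-methylpent-3-en-1-yn-1-yl]-3,5,5-trimethylcyclohex-3-en-1-yl]oxy}dimethylsilane (allylic bromide)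
Conditions: CBr4, PPh3, CH2Cl2, −20 to 0 °C
Reagents that add atoms: carbon tetrabromide, BrC(Br)(Br)Br
Why: Appel bromination: bromide displaces the alkoxyphosphonium group at the primary allylic carbon in an SN2 step under neutral conditions, so no allyl cation forms and both the E geometry at C9=C10 (carotenoid numbering) and the silyl ether should be kept.

Step 7
Reactants: 9 allylic bromide
Product: 10 tributyl[(2E)-5-[(4R)-4-[(tert-butyldimethylsilyl)oxy]-2,6,6-trimethylcyclohex-1-en-1-yl]-3-methylpent-2-en-4-yn-1-yl]phosphonium bromide
Conditions: PBu3, MeCN, rt, argon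
Reagents that add atoms: tributylphosphine, CCCCP(CCCC)CCCC
Why: SN2 quaternisation of a primary allylic bromide by a strongly nucleophilic trialkylphosphine at the unhindered terminus; again no cation, so C9=C10 stays E, and the trialkylphosphonium group is the E-selective variant for the Wittig reaction that follows.

Step 8
Reactants: 10 C15 tributylphosphonium bromide (2.2 equiv); 11 (2E,4E,6E)-2,7-dimethylocta-2,4,6-trienedial
Product: 13 (3R,3'R)-3,3'-bis[(tert-butyldimethylsilyl)oxy]-7,8,7',8'-tetradehydro-β,β-carotene (alloxanthin bis-silyl ether), via C25 apo-aldehyde 12 (not isolated)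
Conditions: NaOMe (in MeOH) added to 10 and 11 in CH2Cl2, 0 °C to rt, dark, argon
Reagents that add atoms: none
Why: Two-fold Wittig olefination: the allylic ylide formed in situ from 10 condenses with one formyl group of 11 to give 12 and then with the other; allylic trialkylphosphonium ylides are known to favour E olefins, so C11=C12 and C11'=C12' should form E at room temperature without a heating period that could isomerise C9=C10.

Step 9
Reactants: 13 alloxanthin bis-silyl ether
Product: 14 (3R,3'R)-7,8,7',8'-tetradehydro-β,β-carotene-3,3'-diol (alloxanthin)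
Conditions: TBAF, THF, 0 °C to rt, dark
Reagents that add atoms: none
Why: Fluoride cleavage of two secondary silyl ethers; the mildly basic conditions should leave the polyene, the ene-yne units and both carbinol centres untouched.

Step 10
Reactants: 14 alloxanthin
Product: 15 (3S,4S,3'R)-7,8,7',8'-tetradehydro-β,β-carotene-3,4,3'-triol ((3S,4S,3'R)-4-hydroxyalloxanthin)
Conditions: engineered cytochrome P450 carotenoid C4-hydroxylase (CYP2J19-type variant, no partner dehydrogenase), cytochrome P450 reductase, NADP+ (cat.), glucose dehydrogenase, D-glucose, O2 (air), Tween 80 micelles, phosphate buffer pH 7.4, 30 °C, dark, stopped at partial conversion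
Reagents that add atoms: dioxygen, O=O
Why: Proposed new method: the haem iron is reduced, binds O2 and is converted to the oxoiron porphyrin radical cation (iron formally tetravalent), which abstracts the C4 hydrogen on the ring face opposite the C3 hydroxyl; the radical is allylic to C5=C6 and delocalised into C7≡C8, and the iron-bound hydroxyl rebounds at C4 on the face the hydrogen left, so the C4–O bond forms with retention and trans to C3–OH. The closest known reaction type is the P450-catalysed C4 oxygenation of 3-hydroxy-β-ring carotenoids such as zeaxanthin, which runs through 4-hydroxy intermediates to 4-ketones, together with P450 allylic hydroxylation of terpenes in general; a stop at the carbinol on a 7,8-didehydro substrate has not been shown. No ring is formed. The single new stereocentre, C4, is controlled by the catalyst: a hydrogen bond to the C3 hydroxyl and the fit of the gem-dimethyl group are expected to present only the anti C4–H to the oxo ligand, and that face is also the less hindered one. Site selectivity (C4 against the C18, C19 and C20 methyl groups, nine alkenes and two alkynes) rests on the binding pocket and on C4 being the only secondary allylic C–H bond; rebound at C4 and not at C6 or C8 is favoured by proximity to iron and by keeping the ene-yne conjugated. Oxidation beyond the alcohol is limited by using the hydroxylase without the separate dehydrogenase thought to complete ketone formation in animal systems, and by engineering against a second turnover at C4. Because the two rings of 14 are homotopic, the first hydroxylation gives 15 whichever end binds; the second end is spared by stopping early and recycling 14, which separates readily from the more polar triol and tetrol by chromatography before crystallisation of 15.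

## Compound list

1 | ketoisophorone (2,6,6-trimethylcyclohex-2-ene-1,4-dione) | CC1=CC(=O)CC(C)(C)C1=O | starting material
2 | (6R)-2,2,6-trimethylcyclohexane-1,4-dione | C[C@@H]1CC(=O)CC(C)(C)C1=O | intermediate
3 | (4R,6R)-4-hydroxy-2,2,6-trimethylcyclohexan-1-one | C[C@@H]1C[C@@H](O)CC(C)(C)C1=O | intermediate
4 | (4R,6R)-4-[(tert-butyldimethylsilyl)oxy]-2,2,6-trimethylcyclohexan-1-one | C[C@@H]1C[C@@H](O[Si](C)(C)C(C)(C)C)CC(C)(C)C1=O | intermediate
5 | lithium (4R)-4-[(tert-butyldimethylsilyl)oxy]-2,6,6-trimethylcyclohex-1-en-1-olate | [Li+].CC1=C([O-])C(C)(C)C[C@H](O[Si](C)(C)C(C)(C)C)C1 | intermediate (not isolated)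
6 | (4R)-4-[(tert-butyldimethylsilyl)oxy]-2,6,6-trimethylcyclohex-1-en-1-yl trifluoromethanesulfonate | CC1=C(OS(=O)(=O)C(F)(F)F)C(C)(C)C[C@H](O[Si](C)(C)C(C)(C)C)C1 | intermediate
7 | (E)-3-methylpent-2-en-4-yn-1-ol | C#C/C(C)=C/CO | starting material
8 | (2E)-5-[(4R)-4-[(tert-butyldimethylsilyl)oxy]-2,6,6-trimethylcyclohex-1-en-1-yl]-3-methylpent-2-en-4-yn-1-ol | CC1=C(C#C/C(C)=C/CO)C(C)(C)C[C@H](O[Si](C)(C)C(C)(C)C)C1 | intermediate
9 | tert-butyl{[(1R)-4-[(3E)-5-bromo-3-methylpent-3-en-1-yn-1-yl]-3,5,5-trimethylcyclohex-3-en-1-yl]oxy}dimethylsilane | CC1=C(C#C/C(C)=C/CBr)C(C)(C)C[C@H](O[Si](C)(C)C(C)(C)C)C1 | intermediate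
10 | tributyl[(2E)-5-[(4R)-4-[(tert-butyldimethylsilyl)oxy]-2,6,6-trimethylcyclohex-1-en-1-yl]-3-methylpent-2-en-4-yn-1-yl]phosphonium bromide | CC1=C(C#C/C(C)=C/C[P+](CCCC)(CCCC)CCCC)C(C)(C)C[C@H](O[Si](C)(C)C(C)(C)C)C1.[Br-] | intermediate
11 | (2E,4E,6E)-2,7-dimethylocta-2,4,6-trienedial | O=C/C(C)=C/C=C/C=C(C)/C=O | starting material
12 | (2E,4E,6E,8E,10E)-13-[(4R)-4-[(tert-butyldimethylsilyl)oxy]-2,6,6-trimethylcyclohex-1-en-1-yl]-2,7,11-trimethyltrideca-2,4,6,8,10-pentaen-12-ynal (C25 apo-aldehyde) | CC1=C(C#C/C(C)=C/C=C/C(C)=C/C=C/C=C(C)/C=O)C(C)(C)C[C@H](O[Si](C)(C)C(C)(C)C)C1 | intermediate (not isolated)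
13 | (3R,3'R)-3,3'-bis[(tert-butyldimethylsilyl)oxy]-7,8,7',8'-tetradehydro-β,β-carotene | CC1=C(C#C/C(C)=C/C=C/C(C)=C/C=C/C=C(C)/C=C/C=C(\C)C#CC2=C(C)C[C@@H](O[Si](C)(C)C(C)(C)C)CC2(C)C)C(C)(C)C[C@H](O[Si](C)(C)C(C)(C)C)C1 | intermediate
14 | (3R,3'R)-alloxanthin | CC1=C(C#C/C(C)=C/C=C/C(C)=C/C=C/C=C(C)/C=C/C=C(\C)C#CC2=C(C)C[C@@H](O)CC2(C)C)C(C)(C)C[C@H](O)C1 | intermediate
15 | (3S,4S,3'R)-4-hydroxyalloxanthin | CC1=C(C#C/C(C)=C/C=C/C(C)=C/C=C/C=C(C)/C=C/C=C(\C)C#CC2=C(C)[C@H](O)[C@@H](O)CC2(C)C)C(C)(C)C[C@H](O)C1 | target

## Step count and risks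

Total: 10 steps. Longest linear sequence: 10 steps (1 → 15); 7 and 11 are purchased.

**Step 10 (key step, proposed new method).** The linear ene-yne end may not bind productively, oxidation may run on past the carbinol, both ends may be hydroxylated, hydrogen may be abstracted from the wrong face, or oxygen may be transferred to a chain alkene. The fallback gives up the late C–H oxidation for a convergent assembly by known reactions. It sets out from 8 and from apo-aldehyde 12 (isolable when 10 is added slowly to an excess of 11) and returns at 15.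
- Acetylation of 8 (Ac2O, pyridine) gives the allylic acetate F1.
- Allylic oxidation of the ring methylene with CrO3·3,5-dimethylpyrazole gives the 4-oxo enone F2.
- Luche reduction (NaBH4, CeCl3·7H2O, MeOH, −78 °C) gives the trans carbinol F3. The silyloxy group should sit pseudo-equatorial (avoiding the axial C1 methyl) and hydride should enter axially; any cis isomer is removed by chromatography.
- Silylation (TBSOTf, 2,6-lutidine) gives the bis-silyl acetate F4, and methanolysis (K2CO3, MeOH) the bis-silyl dienynol F5.
- Appel bromination gives the bromide F6 and PBu3 the phosphonium salt F7.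
- Wittig condensation of F7 with 12 (NaOMe added to the mixture) gives the tris-silyl ether F8, and TBAF releases 15.

**Step 8.** The 9E geometry may erode through the delocalised allyl ylide, E selectivity at the new double bonds may be incomplete, or the reaction may stall at mono-condensation. The fallback reverses the polarity so that C9=C10 sits in the electrophile. It sets out from 8 and 11 and returns at 13.
- MnO2 oxidation of 8 gives the enynal F9.
- NaBH4 reduction of 11 gives the C10 diol F10, PBr3 the dibromide F11, and an Arbuzov reaction with P(OEt)3 the bis(phosphonate) F12.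
- KOt-Bu added to F12 and two equivalents of F9 in THF effects a double Horner–Wadsworth–Emmons olefination to 13.

**Step 5 (and step 4).** Enolisation and O-triflation of the hindered ketone may be sluggish, oxidative addition of the tetrasubstituted triflate slow, and the enynol may homocouple oxidatively. The fallback is the addition–dehydration sequence. It sets out from 4 and 7 and returns at 8.
- Silylation of 7 gives the silyl ether F13, and n-BuLi (THF, −78 °C) its lithium acetylide F14.
- Addition of F14 to 4 gives the tertiary propargylic carbinol F15 (either C1 epimer serves).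
- Dehydration (POCl3, pyridine; a syn-eliminating sulfamate reagent if the hydroxyl and the neighbouring hydrogen prove syn) gives the bis-silyl dienyne F16.
- Selective cleavage of the primary allylic silyl ether (pyridinium p-toluenesulfonate, MeOH) gives 8.

**Step 2.** Incomplete facial selectivity, or epimerisation of the α-methyl centre before reduction, would erode the configuration of the future C3 and C3'. The fallback is substrate-controlled hydrogenation of 2 over Raney Ni (Ni–Al alloy leached with NaOH). Hydrogen should add mainly from the face away from the axial methyl to give 3. The minor cis epimer F17 is removed by crystallisation or chromatography, and the route is rejoined at 3.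

## Further compounds

F1 | step 10 | (2E)-5-[(4R)-4-[(tert-butyldimethylsilyl)oxy]-2,6,6-trimethylcyclohex-1-en-1-yl]-3-methylpent-2-en-4-yn-1-yl acetate | CC1=C(C#C/C(C)=C/COC(C)=O)C(C)(C)C[C@H](O[Si](C)(C)C(C)(C)C)C1
F2 | step 10 | (2E)-5-[(4S)-4-[(tert-butyldimethylsilyl)oxy]-2,6,6-trimethyl-3-oxocyclohex-1-en-1-yl]-3-methylpent-2-en-4-yn-1-yl acetate | CC1=C(C#C/C(C)=C/COC(C)=O)C(C)(C)C[C@H](O[Si](C)(C)C(C)(C)C)C1=O
F3 | step 10 | (2E)-5-[(3S,4S)-4-[(tert-butyldimethylsilyl)oxy]-3-hydroxy-2,6,6-trimethylcyclohex-1-en-1-yl]-3-methylpent-2-en-4-yn-1-yl acetate | CC1=C(C#C/C(C)=C/COC(C)=O)C(C)(C)C[C@H](O[Si](C)(C)C(C)(C)C)[C@H]1O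
F4 | step 10 | (2E)-5-[(3S,4S)-3,4-bis[(tert-butyldimethylsilyl)oxy]-2,6,6-trimethylcyclohex-1-en-1-yl]-3-methylpent-2-en-4-yn-1-yl acetate | CC1=C(C#C/C(C)=C/COC(C)=O)C(C)(C)C[C@H](O[Si](C)(C)C(C)(C)C)[C@H]1O[Si](C)(C)C(C)(C)C
F5 | step 10 | (2E)-5-[(3S,4S)-3,4-bis[(tert-butyldimethylsilyl)oxy]-2,6,6-trimethylcyclohex-1-en-1-yl]-3-methylpent-2-en-4-yn-1-ol | CC1=C(C#C/C(C)=C/CO)C(C)(C)C[C@H](O[Si](C)(C)C(C)(C)C)[C@H]1O[Si](C)(C)C(C)(C)C
F6 | step 10 | (3S,4S)-1-[(3E)-5-bromo-3-methylpent-3-en-1-yn-1-yl]-3,4-bis[(tert-butyldimethylsilyl)oxy]-2,6,6-trimethylcyclohex-1-ene | CC1=C(C#C/C(C)=C/CBr)C(C)(C)C[C@H](O[Si](C)(C)C(C)(C)C)[C@H]1O[Si](C)(C)C(C)(C)C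
F7 | step 10 | tributyl[(2E)-5-[(3S,4S)-3,4-bis[(tert-butyldimethylsilyl)oxy]-2,6,6-trimethylcyclohex-1-en-1-yl]-3-methylpent-2-en-4-yn-1-yl]phosphonium bromide | CC1=C(C#C/C(C)=C/C[P+](CCCC)(CCCC)CCCC)C(C)(C)C[C@H](O[Si](C)(C)C(C)(C)C)[C@H]1O[Si](C)(C)C(C)(C)C.[Br-]
F8 | step 10 | (3S,4S,3'R)-3,4,3'-tris[(tert-butyldimethylsilyl)oxy]-7,8,7',8'-tetradehydro-β,β-carotene | CC1=C(C#C/C(C)=C/C=C/C(C)=C/C=C/C=C(C)/C=C/C=C(\C)C#CC2=C(C)[C@H](O[Si](C)(C)C(C)(C)C)[C@@H](O[Si](C)(C)C(C)(C)C)CC2(C)C)C(C)(C)C[C@H](O[Si](C)(C)C(C)(C)C)C1
F9 | step 8 | (2E)-5-[(4R)-4-[(tert-butyldimethylsilyl)oxy]-2,6,6-trimethylcyclohex-1-en-1-yl]-3-methylpent-2-en-4-ynal | CC1=C(C#C/C(C)=C/C=O)C(C)(C)C[C@H](O[Si](C)(C)C(C)(C)C)C1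
F10 | step 8 | (2E,4E,6E)-2,7-dimethylocta-2,4,6-triene-1,8-diol | OC/C(C)=C/C=C/C=C(C)/CO
F11 | step 8 | (2E,4E,6E)-1,8-dibromo-2,7-dimethylocta-2,4,6-triene | BrC/C(C)=C/C=C/C=C(C)/CBr
F12 | step 8 | tetraethyl [(2E,4E,6E)-2,7-dimethylocta-2,4,6-triene-1,8-diyl]bis(phosphonate) | CCOP(=O)(OCC)C/C(C)=C/C=C/C=C(C)/CP(=O)(OCC)OCC
F13 | step 5 | tert-butyldimethyl{[(2E)-3-methylpent-2-en-4-yn-1-yl]oxy}silane | C#C/C(C)=C/CO[Si](C)(C)C(C)(C)C
F14 | step 5 | lithium acetylide of F13 | [Li]C#C/C(C)=C/CO[Si](C)(C)C(C)(C)C
F15 | step 5 | (4R,6R)-4-[(tert-butyldimethylsilyl)oxy]-1-[(3E)-5-[(tert-butyldimethylsilyl)oxy]-3-methylpent-3-en-1-yn-1-yl]-2,2,6-trimethylcyclohexan-1-ol (C1 epimers) | C[C@@H]1C[C@@H](O[Si](C)(C)C(C)(C)C)CC(C)(C)C1(O)C#C/C(C)=C/CO[Si](C)(C)C(C)(C)C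
F16 | step 5 | tert-butyl{[(2E)-5-[(4R)-4-[(tert-butyldimethylsilyl)oxy]-2,6,6-trimethylcyclohex-1-en-1-yl]-3-methylpent-2-en-4-yn-1-yl]oxy}dimethylsilane | CC1=C(C#C/C(C)=C/CO[Si](C)(C)C(C)(C)C)C(C)(C)C[C@H](O[Si](C)(C)C(C)(C)C)C1
F17 | step 2 | (4S,6R)-4-hydroxy-2,2,6-trimethylcyclohexan-1-one | C[C@@H]1C[C@H](O)CC(C)(C)C1=O
A1 | alternative 1 | (3S,4R)-3,4-epoxide of the silylated ring enyne (carotenoid numbering) | C[Si](C)(C)C#CC1=C(C)[C@H]2O[C@H]2CC1(C)C
A2 | alternative 1 | trimethyl[(2,6,6-trimethylcyclohexa-1,3-dien-1-yl)ethynyl]silane | C[Si](C)(C)C#CC1=C(C)C=CCC1(C)C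
A3 | alternative 2 | tris(tert-butyldimethylsilyl) ether of the target | CC1=C(C#C/C(C)=C/C=C/C(C)=C/C=C/C=C(C)/C=C/C=C(\C)C#CC2=C(C)[C@H](O[Si](C)(C)C(C)(C)C)[C@@H](O[Si](C)(C)C(C)(C)C)CC2(C)C)C(C)(C)C[C@H](O[Si](C)(C)C(C)(C)C)C1
A4 | alternative 2 | crocetindial | O=C/C(C)=C/C=C/C(C)=C/C=C/C=C(C)/C=C/C=C(\C)C=O
A5 | alternative 2 | {[(4R)-4-[(tert-butyldimethylsilyl)oxy]-2,6,6-trimethylcyclohex-1-en-1-yl]methanesulfonyl}benzene | CC1=C(CS(=O)(=O)c2ccccc2)C(C)(C)C[C@H](O[Si](C)(C)C(C)(C)C)C1
A6 | alternative 2 | {[(3S,4S)-3,4-bis[(tert-butyldimethylsilyl)oxy]-2,6,6-trimethylcyclohex-1-en-1-yl]methanesulfonyl}benzene | CC1=C(CS(=O)(=O)c2ccccc2)C(C)(C)C[C@H](O[Si](C)(C)C(C)(C)C)[C@H]1O[Si](C)(C)C(C)(C)C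
A7 | alternative 3 | 3,4-bis(tert-butyldimethylsilyl) ether of the target | CC1=C(C#C/C(C)=C/C=C/C(C)=C/C=C/C=C(C)/C=C/C=C(\C)C#CC2=C(C)[C@H](O[Si](C)(C)C(C)(C)C)[C@@H](O[Si](C)(C)C(C)(C)C)CC2(C)C)C(C)(C)C[C@H](O)C1
A8 | alternative 3 | [(2E,4E,6E)-9-[(4R)-4-hydroxy-2,6,6-trimethylcyclohex-1-en-1-yl]-3,7-dimethylnona-2,4,6-trien-8-yn-1-yl]triphenylphosphonium bromide | CC1=C(C#C/C(C)=C/C=C/C(C)=C/C[P+](c2ccccc2)(c2ccccc2)c2ccccc2)C(C)(C)C[C@H](O)C1.[Br-]
A9 | alternative 3 | (2E,4E,6E)-9-[(3S,4S)-3,4-bis[(tert-butyldimethylsilyl)oxy]-2,6,6-trimethylcyclohex-1-en-1-yl]-3,7-dimethylnona-2,4,6-trien-8-ynal | CC1=C(C#C/C(C)=C/C=C/C(C)=C/C=O)C(C)(C)C[C@H](O[Si](C)(C)C(C)(C)C)[C@H]1O[Si](C)(C)C(C)(C)C
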